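The vessel took L in portions over the catalyst charge E, and the question was what would stand in it at 15 d.

- Saturday's: L 0.10 M (in portions, 3); E 0.20 mM; the very flask that is asked about, followed so far; portions every 2.5 h
- flask: L 0.10 M (in portions, 3); E 0.20 mM; time 15 d; the portions of L follow each other after 2.5 h, the first at the start

Saturday's run (percent of the L charged)

| time / d | L / % | X / % | G / % |
|---|---|---|---|
| 0.250 | 59.7 | 5.6 | 6.1 |
| 0.333 | 47.4 | 14.4 | 10.9 |
| 0.500 | 30.9 | 26.2 | 12.6 |
| 0.833 | 19.6 | 42.7 | 15.4 |
| 1.25 | 12.7 | 48.2 | 18.7 |
| 2.08 | 11.4 | 50.5 | 19.2 |
| 3.00 | 12.2 | 49.1 | 18.3 |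

(standard deviation of a reading: 1 percentage point)

- reactions considered so far: L + D <-> X + D; X + D <-> G + D; G <-> Q; Q <-> L; 2 D <-> J; E -> D
- the reaction counts as stopped when no species that holds the L changes by six tenths of a point or more over the second half of the time

- the state of affairs at 15 d: stopped, and by what, or still going (forward and back rates have come level / it is still moving / no working catalyst is left / all of L has reacted)
- how much of the L has reacted by 15 d
- how much X there is at 15 d, in percent of the L charged
- how much G there is at 15 d, in percent of the L charged

My bench rule for such a flask was plain: if the last 3 readings lie flat within the scatter, call the reaction over and take their mean. Applied honestly, this gave X at 49.3 %, from the readings between 1.25 d and 3.00 d.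

But flatness is a limit on drift, not a proof of none. The difference of two readings carries √2 times 1 percentage point, so a drift of that size across the window goes unseen. I called the time past the last reading in which such a hidden drift grows to one standard deviation the trust span T:

T = 1.75 d / √2 = 1.24 d

So the rule reached to 4.24 d, and the asked 15 d lay well beyond that:

(12.0 d) / T = 9.68 standard deviations of drift left open

That was the border of the rule. Past it I leaned on a second fact: the readings of X had climbed 17 points in 0.333 d, and later lay flat within the scatter over a window 5.26 times as long. I committed to the mean, read as level forward and back rates (thermodynamic control), with that margin named.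

The forecast said forward and back rates have come level, with 88 % of L reacted, X at 49.5 % and G at 18.8 %. Its ground was that the plateau “looks like true equilibrium around the whole cycle”. Its X stood slightly above my mean.

The flask gave forward and back rates have come level, with 87.1 % of L reacted, X at 50.2 % and G at 18.6 %.

    L + D ⇌ X + D, rate k1*[L]*[D] forward; the back reaction follows from the equilibrium constant (K = 3.90, k = 0.155 M⁻¹ s⁻¹)
    X + D ⇌ G + D, rate k2*[D]*[X] forward; the back reaction follows from the equilibrium constant (K = 0.371, k = 3.19 M⁻¹ s⁻¹)
    G ⇌ Q (K = 0.980, k = 6.14 × 10⁻⁵ s⁻¹)
    Q ⇌ L (k = 3.72 × 10⁻⁵ s⁻¹)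
    2 D ⇌ J, settled at all times (K = 55000 M⁻¹)
    E → D (k = 1.25 × 10⁻⁵ s⁻¹)

The same flask read at 6.0 d, where T left 2.42 standard deviations open, held X at 50.2 %, and at 15 d, where T left 9.68 open, it held X at 50.2 %. The relaxation half-life of Q and L by their own step, both ways together, was 0.0892 d, shorter than T, and 15 d holds 168 such half-lives.

(The runs stem from a simulated flask with made-up constants, noise included.)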